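## Retrosynthetic overview

1. Target 17 is a cis-(3R,4R)-isoflavan-4-ol (ring C: O1, C2, C3, C4; primed locants for ring B); it comes from its 5-O-allyl ether 16 by zerovalent-palladium deallylation.
2. 16 comes from the acyclic aldehyde 13 by closing ring C through the C3–C4 bond in one flask: carbene-catalysed vinylogous Stetter (1,6-) addition of the ring-A aldehyde carbon (C4) to a p-quinone methide, then transfer hydrogenation with dynamic kinetic resolution that sets C3 and C4.
3. Enabling feature: the free 4'-OH of ring B is para to C1', the ring carbon that carries C3. Unmasking the 4'-oxygen therefore expels a leaving group from C3 and makes C3 the electrophilic exocyclic carbon of a quinone methide. The resulting C3–H lies between ring B and the C4 carbonyl, is labile, and lets one catalyst fix both centres.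
4. 13 comes from ketone 9 (ketone-selective reduction, acetylation), and 9 from phenacyl bromide 6 plus phenol 8 (Williamson ether, O1–C2). 6 comes from acetophenone 1 (iodination, silylation, Stille prenylation, bromination); 8 from the symmetric dihydroxybenzaldehyde 7 (mono-allylation).
5. Rings A and B are bought as arenes; ring C is the only ring formed (step 9).

Key step: step 9

Remark: the SMILES is read as the cis-(3R,4R) isomer (3-aryl and 4-OH on the same face of ring C); 1 and 7 are taken as catalogue compounds.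
Abbreviations: ArB = 2-methoxy-5-(3-methylbut-2-en-1-yl)-4-[(triisopropylsilyl)oxy]phenyl; TsDPEN = N-tosyl-1,2-diphenylethane-1,2-diamine (monodeprotonated ligand).

## Route

Step 1
Reactants: 1 1-(4-hydroxy-2-methoxyphenyl)ethan-1-one
Product: 2 1-(4-hydroxy-5-iodo-2-methoxyphenyl)ethan-1-one
Conditions: NIS (1.0 equiv), TsOH·H2O (10 mol%), MeCN, 0 °C to rt
Reagents that add atoms: N-iodosuccinimide O=C1CCC(=O)N1I
Why: Electrophilic aromatic iodination ortho to the phenol should go to C5 (para to OMe, unhindered) in preference to C3, which is squeezed between OH and OMe.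

Step 2
Reactants: 2 1-(4-hydroxy-5-iodo-2-methoxyphenyl)ethan-1-one
Product: 3 1-{5-iodo-2-methoxy-4-[(triisopropylsilyl)oxy]phenyl}ethan-1-one
Conditions: TIPSCl, imidazole, DMF, rt
Reagents that add atoms: chlorotriisopropylsilane CC(C)[Si](Cl)(C(C)C)C(C)C
Why: Imidazole-promoted silyl ether formation masks the phenol for the coupling, enolate and alkylation steps and installs the fluoride-labile trigger used in step 9.

Step 3
Reactants: 3 1-{5-iodo-2-methoxy-4-[(triisopropylsilyl)oxy]phenyl}ethan-1-one
Product: 4 1-ArB-ethan-1-one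
Conditions: tributyl(3-methylbut-2-en-1-yl)stannane, Pd(PPh3)4 (5 mol%), LiCl, DMF, 90 °C
Reagents that add atoms: tributyl(3-methylbut-2-en-1-yl)stannane CCCC[Sn](CCCC)(CCCC)CC=C(C)C
Why: Stille coupling of the aryl iodide under zerovalent palladium should give the linear prenyl arene, because transfer through the gamma carbon would build a quaternary centre, and the neutral conditions leave the ketone and silyl ether alone.

Step 4
Reactants: 4 1-ArB-ethan-1-one
Product: 6 2-bromo-1-ArB-ethan-1-one, via silyl enol ether 5 (not isolated)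
Conditions: LiN(SiMe3)2, Me3SiCl, THF, −78 °C; then NBS, THF, −78 to 0 °C
Reagents that add atoms: N-bromosuccinimide O=C1CCC(=O)N1Br; chlorotrimethylsilane C[Si](C)(C)Cl (its atoms stay only in 5)
Why: Alpha-bromination via the enol silane should be chemoselective because the silyl enol ether reacts with NBS far faster than the trisubstituted prenyl alkene or the acyl-deactivated ring.

Step 5
Reactants: 7 2,6-dihydroxy-4-methoxybenzaldehyde
Product: 8 2-(allyloxy)-6-hydroxy-4-methoxybenzaldehyde
Conditions: allyl bromide (1.0 equiv), K2CO3 (1.1 equiv), acetone, rt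
Reagents that add atoms: allyl bromide C=CCBr
Why: Williamson ether synthesis on a twofold-symmetric diol needs no regiocontrol, and after the first alkylation the remaining OH is hydrogen-bonded to the aldehyde and less nucleophilic, so the reaction should stop at the mono-ether.

Step 6
Reactants: 6 2-bromo-1-ArB-ethan-1-one; 8 2-(allyloxy)-6-hydroxy-4-methoxybenzaldehyde
Product: 9 2-(allyloxy)-4-methoxy-6-(2-ArB-2-oxoethoxy)benzaldehyde
Conditions: K2CO3, acetone, rt
Reagents that add atoms: none
Why: Williamson etherification with a phenacyl bromide is fast at room temperature, where the Rap–Stoermer aldol closure to a benzofuran and carbonate cleavage of the aryl silyl ether should remain slow; this forms the O1–C2 bond.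

Step 7
Reactants: 9 2-(allyloxy)-4-methoxy-6-(2-ArB-2-oxoethoxy)benzaldehyde
Product: 12 racemic 2-(allyloxy)-6-(2-ArB-2-hydroxyethoxy)-4-methoxybenzaldehyde, via tert-butyl aldimine 10 (not isolated), via imine alcohol 11 (not isolated)
Conditions: t-BuNH2, 4 Å MS, CH2Cl2, rt; then LiAlH(OtBu)3, THF, −78 to −20 °C; then aq. AcOH/NaOAc (pH 5), THF, rt
Reagents that add atoms: water O (returns the aldehyde oxygen on hydrolysis); tert-butylamine CC(C)(C)N (its atoms stay only in 10 and 11)
Why: Ketone-selective hydride reduction with in-situ protection: only the aldehyde condenses with the bulky amine, the aldimine is inert to LiAlH(OtBu)3 at low temperature, and buffered hydrolysis returns the aldehyde; the new centre is left racemic on purpose because step 9 erases it.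

Step 8
Reactants: 12 racemic 2-(allyloxy)-6-(2-ArB-2-hydroxyethoxy)-4-methoxybenzaldehyde
Product: 13 racemic 2-[3-(allyloxy)-2-formyl-5-methoxyphenoxy]-1-ArB-ethyl acetate
Conditions: Ac2O, Et3N, DMAP (cat.), CH2Cl2, 0 °C (purification on Et3N-deactivated silica)
Reagents that add atoms: acetic anhydride CC(=O)OC(C)=O
Why: DMAP-catalysed acylation turns the benzylic hydroxyl into the leaving group for quinone methide release, and the aldehyde, silyl ether and alkenes are inert to it.

Step 9
Reactants: 13 racemic 2-[3-(allyloxy)-2-formyl-5-methoxyphenoxy]-1-ArB-ethyl acetate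
Product: 16 (3R,4R)-5-(allyloxy)-3-[4-hydroxy-2-methoxy-5-(3-methylbut-2-en-1-yl)phenyl]-7-methoxychroman-4-ol, via p-quinone methide 14 (not isolated), via racemic isoflavanone 15 (not isolated)
Conditions: 2-(pentafluorophenyl)-6,7-dihydro-5H-pyrrolo[2,1-c][1,2,4]triazol-2-ium tetrafluoroborate (20 mol%), CsF (2.5 equiv), 18-crown-6 (20 mol%), MeCN, 0 °C to rt; then, in the same flask, RuCl(p-cymene)[(R,R)-TsDPEN] (3 mol%), HCO2H/Et3N (2:5), 40 °C
Reagents that add atoms: none
Why: Proposed new method: fluoride cleaves the 4'-O–Si bond of 13 and the phenoxide expels the benzylic acetate, which turns C3 into the exocyclic carbon of p-quinone methide 14, while the triazolylidene adds to the aldehyde so that C4 becomes an acyl anion (Breslow intermediate) and attacks C3 in a vinylogous Stetter (1,6-) addition; rearomatisation of ring B and release of the carbene give isoflavanone 15, which the ruthenium hydride added to the same flask reduces. The closest known reactions are the carbene-catalysed 1,6-addition of aldehydes to stable p-quinone methides, the carbene-catalysed Stetter and crossed-benzoin closures of O-tethered salicylaldehydes to chroman-4-ones, the fluoride-triggered release of quinone methides from silyloxybenzyl acetates and the Noyori transfer hydrogenation of isoflavanones with dynamic kinetic resolution; new is the intramolecular addition to a transient p-quinone methide without blocking groups. Ring C closes in the 6-exo-trig mode (C4 onto C3, the C3=C1' double bond stays outside the new ring). C3 is formed racemic and stays labile in the amine-rich medium (enolisation and reversible oxa-Michael ring opening), so C3 and C4 are both set by the (R,R)-TsDPEN ruthenium hydride, which should reduce the 3R ketone faster and deliver hydride to C4 anti to the 3-aryl group, giving the cis (3R,4R) alcohol in the same facial sense as its known (R)-selective reduction of chroman-4-one. The step needs C–C bond formation to outrun proton loss from C2 of 14 (which would give an inert aryl styryl ether): the six-membered transition state, the reversible capture of 14 by acetate or fluoride that keeps its concentration low, the small carbene at the hindered aldehyde and the 2'-methoxy group that tempers 14 should secure this, and the basic formate medium spares the acid-labile C4 alcohol.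

Step 10
Reactants: 16 (3R,4R)-5-(allyloxy)-3-[4-hydroxy-2-methoxy-5-(3-methylbut-2-en-1-yl)phenyl]-7-methoxychroman-4-ol
Product: 17 (3R,4R)-3-[4-hydroxy-2-methoxy-5-(3-methylbut-2-en-1-yl)phenyl]-7-methoxychromane-4,5-diol
Conditions: Pd(PPh3)4 (5 mol%), morpholine, THF, rt
Reagents that add atoms: none
Why: Tsuji–Trost-type deallylation, in which zerovalent palladium ionises the aryl allyl ether and morpholine captures the allyl group, runs under neutral to basic conditions that should spare the acid-labile C4 benzylic alcohol, the C-prenyl group and both stereocentres.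

## Compound list

1 | 1-(4-hydroxy-2-methoxyphenyl)ethan-1-one | CC(=O)c1ccc(O)cc1OC | starting material
2 | 1-(4-hydroxy-5-iodo-2-methoxyphenyl)ethan-1-one | CC(=O)c1cc(I)c(O)cc1OC | intermediate
3 | 1-{5-iodo-2-methoxy-4-[(triisopropylsilyl)oxy]phenyl}ethan-1-one | CC(=O)c1cc(I)c(O[Si](C(C)C)(C(C)C)C(C)C)cc1OC | intermediate
4 | 1-{2-methoxy-5-(3-methylbut-2-en-1-yl)-4-[(triisopropylsilyl)oxy]phenyl}ethan-1-one | CC(=O)c1cc(CC=C(C)C)c(O[Si](C(C)C)(C(C)C)C(C)C)cc1OC | intermediate
5 | trimethylsilyl enol ether of 4, trimethyl({1-[2-methoxy-5-(3-methylbut-2-en-1-yl)-4-(triisopropylsilyloxy)phenyl]vinyl}oxy)silane (not isolated) | C=C(O[Si](C)(C)C)c1cc(CC=C(C)C)c(O[Si](C(C)C)(C(C)C)C(C)C)cc1OC | intermediate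
6 | 2-bromo-1-{2-methoxy-5-(3-methylbut-2-en-1-yl)-4-[(triisopropylsilyl)oxy]phenyl}ethan-1-one | BrCC(=O)c1cc(CC=C(C)C)c(O[Si](C(C)C)(C(C)C)C(C)C)cc1OC | intermediate
7 | 2,6-dihydroxy-4-methoxybenzaldehyde | COc1cc(O)c(C=O)c(O)c1 | starting material
8 | 2-(allyloxy)-6-hydroxy-4-methoxybenzaldehyde | COc1cc(O)c(C=O)c(OCC=C)c1 | intermediate
9 | 2-(allyloxy)-4-methoxy-6-(2-{2-methoxy-5-(3-methylbut-2-en-1-yl)-4-[(triisopropylsilyl)oxy]phenyl}-2-oxoethoxy)benzaldehyde | COc1cc(OCC=C)c(C=O)c(OCC(=O)c2cc(CC=C(C)C)c(O[Si](C(C)C)(C(C)C)C(C)C)cc2OC)c1 | intermediate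
10 | N-tert-butyl aldimine of 9 (not isolated) | COc1cc(OCC=C)c(C=NC(C)(C)C)c(OCC(=O)c2cc(CC=C(C)C)c(O[Si](C(C)C)(C(C)C)C(C)C)cc2OC)c1 | intermediate
11 | N-tert-butyl aldimine of 12, racemic (not isolated) | COc1cc(OCC=C)c(C=NC(C)(C)C)c(OCC(O)c2cc(CC=C(C)C)c(O[Si](C(C)C)(C(C)C)C(C)C)cc2OC)c1 | intermediate
12 | racemic 2-(allyloxy)-6-(2-hydroxy-2-{2-methoxy-5-(3-methylbut-2-en-1-yl)-4-[(triisopropylsilyl)oxy]phenyl}ethoxy)-4-methoxybenzaldehyde | COc1cc(OCC=C)c(C=O)c(OCC(O)c2cc(CC=C(C)C)c(O[Si](C(C)C)(C(C)C)C(C)C)cc2OC)c1 | intermediate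
13 | racemic 2-[3-(allyloxy)-2-formyl-5-methoxyphenoxy]-1-{2-methoxy-5-(3-methylbut-2-en-1-yl)-4-[(triisopropylsilyl)oxy]phenyl}ethyl acetate | COc1cc(OCC=C)c(C=O)c(OCC(OC(C)=O)c2cc(CC=C(C)C)c(O[Si](C(C)C)(C(C)C)C(C)C)cc2OC)c1 | intermediate
14 | 2-(allyloxy)-4-methoxy-6-{2-[2-methoxy-5-(3-methylbut-2-en-1-yl)-4-oxocyclohexa-2,5-dien-1-ylidene]ethoxy}benzaldehyde, p-quinone methide (not isolated) | COc1cc(OCC=C)c(C=O)c(OCC=C2C=C(CC=C(C)C)C(=O)C=C2OC)c1 | intermediate
15 | racemic 5-(allyloxy)-3-[4-hydroxy-2-methoxy-5-(3-methylbut-2-en-1-yl)phenyl]-7-methoxychroman-4-one (not isolated) | COc1cc(OCC=C)c2C(=O)C(c3cc(CC=C(C)C)c(O)cc3OC)COc2c1 | intermediate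
16 | (3R,4R)-5-(allyloxy)-3-[4-hydroxy-2-methoxy-5-(3-methylbut-2-en-1-yl)phenyl]-7-methoxychroman-4-ol | COc1cc(OCC=C)c2c(c1)OC[C@@H](c1cc(CC=C(C)C)c(O)cc1OC)[C@H]2O | intermediate
17 | (3R,4R)-3-[4-hydroxy-2-methoxy-5-(3-methylbut-2-en-1-yl)phenyl]-7-methoxychromane-4,5-diol | COc1cc(O)c2c(c1)OC[C@@H](c1cc(CC=C(C)C)c(O)cc1OC)[C@H]2O | target

## Step count and risks

Total step count: 10. Longest linear sequence: 9 steps (steps 1, 2, 3, 4, 6, 7, 8, 9, 10 from 1).

Steps most likely to fail:

1. Step 9 (carries the label "Proposed new method:"). What may go wrong: proton loss from C2 of the quinone methide (tautomerisation to an aryl styryl ether), or slow carbene addition to the doubly ortho-substituted aldehyde, may outrun C–C bond formation; the salts of the first stage may also slow the hydrogen transfer. Fallback with known chemistry only, setting out from ketone 9: a carbene-catalysed intramolecular crossed aldehyde–ketone benzoin reaction (same triazolium salt, Et3N, THF, rt) should close ring C through the same C3–C4 bond and give the 3-hydroxyisoflavanone F1. SmI2 (THF/MeOH, −78 °C) should then cleave the tertiary alpha-hydroxyl reductively to the racemic isoflavanone silyl ether F2. Noyori transfer hydrogenation with dynamic kinetic resolution (RuCl(p-cymene)[(R,R)-TsDPEN], HCO2H/Et3N 2:5, 40 °C) should give the cis-(3R,4R) alcohol F3. Bu4NF buffered with AcOH (THF, 0 °C) removes the silyl group, and the route is rejoined at 16.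

2. Step 7. What may go wrong: incomplete imine formation at the hindered aldehyde would expose it to hydride (over-reduction), and the hydrolysis may ionise the new electron-rich benzylic alcohol. Fallback that installs the benzylic oxygen before the aldehyde-bearing ring is attached, setting out from bromoketone 6: NaBH4 (MeOH/THF, −20 °C) should give the racemic bromohydrin F4, and Ac2O/pyridine/DMAP the bromo acetate F5. Williamson alkylation of phenol 8 with F5 (K2CO3, NaI cat., DMF, 50 °C) should then give 13 directly, where the route is rejoined (9 and 12 are bypassed).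

3. Step 4. What may go wrong: bromination of the prenyl double bond or of the electron-rich ring, or double bromination, in competition with the enol silane. Fallback without electrophilic halogen, setting out from ketone 4: detrifluoroacetylative diazo transfer (LiN(SiMe3)2, CF3CO2CH2CF3, THF, −78 °C; then MsN3, Et3N, H2O, MeCN, rt) should pass through the trifluoroacetyl ketone F6 to the diazoketone F7. Rh2(OAc)4-catalysed O–H insertion of F7 into phenol 8 (CH2Cl2, rt) should give ketone 9 directly, where the route is rejoined (6 is bypassed).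

Further compounds
F1 | step 9 | racemic 5-(allyloxy)-3-hydroxy-7-methoxy-3-{2-methoxy-5-(3-methylbut-2-en-1-yl)-4-[(triisopropylsilyl)oxy]phenyl}chroman-4-one | COc1cc(OCC=C)c2C(=O)C(O)(c3cc(CC=C(C)C)c(O[Si](C(C)C)(C(C)C)C(C)C)cc3OC)COc2c1
F2 | step 9 | racemic 5-(allyloxy)-7-methoxy-3-{2-methoxy-5-(3-methylbut-2-en-1-yl)-4-[(triisopropylsilyl)oxy]phenyl}chroman-4-one | COc1cc(OCC=C)c2C(=O)C(c3cc(CC=C(C)C)c(O[Si](C(C)C)(C(C)C)C(C)C)cc3OC)COc2c1
F3 | step 9 | (3R,4R)-5-(allyloxy)-7-methoxy-3-{2-methoxy-5-(3-methylbut-2-en-1-yl)-4-[(triisopropylsilyl)oxy]phenyl}chroman-4-ol | COc1cc(OCC=C)c2c(c1)OC[C@@H](c1cc(CC=C(C)C)c(O[Si](C(C)C)(C(C)C)C(C)C)cc1OC)[C@H]2O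
F4 | step 7 | racemic 2-bromo-1-{2-methoxy-5-(3-methylbut-2-en-1-yl)-4-[(triisopropylsilyl)oxy]phenyl}ethan-1-ol | OC(CBr)c1cc(CC=C(C)C)c(O[Si](C(C)C)(C(C)C)C(C)C)cc1OC
F5 | step 7 | racemic 2-bromo-1-{2-methoxy-5-(3-methylbut-2-en-1-yl)-4-[(triisopropylsilyl)oxy]phenyl}ethyl acetate | CC(=O)OC(CBr)c1cc(CC=C(C)C)c(O[Si](C(C)C)(C(C)C)C(C)C)cc1OC
F6 | step 4 | 4,4,4-trifluoro-1-{2-methoxy-5-(3-methylbut-2-en-1-yl)-4-[(triisopropylsilyl)oxy]phenyl}butane-1,3-dione | O=C(CC(=O)C(F)(F)F)c1cc(CC=C(C)C)c(O[Si](C(C)C)(C(C)C)C(C)C)cc1OC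
F7 | step 4 | 2-diazo-1-{2-methoxy-5-(3-methylbut-2-en-1-yl)-4-[(triisopropylsilyl)oxy]phenyl}ethan-1-one | [N-]=[N+]=CC(=O)c1cc(CC=C(C)C)c(O[Si](C(C)C)(C(C)C)C(C)C)cc1OC
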